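**Strategy.** Everything rests on cutting ring A out of the isoflavone: its four bonds C8–C8a, C7–C8, C5–C6 and C4a–C5 are made last, on a finished ring C/ring B unit. The feature exploited is the 2-alkylresorcinol pattern of ring A (C5–OH, C6 prenyl, C7–O) fused to ring C at C4a–C8a. In one operation, a light-induced Wolff rearrangement of a pyranonyl diazoketone in the presence of a prenyl-substituted siloxyalkyne starts a pericyclic cascade that builds ring A with the chelated C5 phenol, the C6 prenyl group and the silylated C7 oxygen in place. The precursor is a 2-diazoacetyl-4-pyranone that already carries the complete, silyl-protected ring B at pyranone C5 (the future C3).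

Key step: step 14

Remark: prenyl = 3-methylbut-2-enyl, TIPS = triisopropylsilyl, Ar = 2-methoxy-3-prenyl-4-(triisopropylsilyloxy)phenyl; the target has no stereocentre, and the sp3 centres that appear in 23 and 25 are racemic and are erased within step 14.

**Ring B boronate**

Step 1
Reactants: 1 4-bromoresorcinol (4-bromobenzene-1,3-diol)
Product: 2 2-bromo-5-(triisopropylsilyloxy)phenol
Conditions: TIPSCl (1.05 equiv), imidazole, CH2Cl2, −20 → 0 °C
Reagents that add atoms: chlorotriisopropylsilane, CC(C)[Si](Cl)(C(C)C)C(C)C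
Why: Silyl ether formation with a bulky chlorosilane is sterically controlled, so the open hydroxyl para to bromine should be silylated in preference to the one crowded by the ortho bromine, the minor isomer and the bis-ether being removable by chromatography.

Step 2
Reactants: 2 2-bromo-5-(triisopropylsilyloxy)phenol; 3 3-chloro-3-methylbut-1-yne
Product: 4 1-bromo-2-(2-methylbut-3-yn-2-yloxy)-4-(triisopropylsilyloxy)benzene
Conditions: CuCl2·2H2O (1 mol %), DBU, MeCN, 0 °C
Reagents that add atoms: none
Why: Copper-catalysed propargylic substitution of a tertiary propargyl chloride by a phenoxide is the standard way to aryl 1,1-dimethylpropargyl ethers and runs at 0 °C, where the aryl bromide and the silyl ether are inert.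

Step 3
Reactants: 4 1-bromo-2-(2-methylbut-3-yn-2-yloxy)-4-(triisopropylsilyloxy)benzene
Product: 5 1-bromo-2-(2-methylbut-3-en-2-yloxy)-4-(triisopropylsilyloxy)benzene
Conditions: H2 (1 atm), Pd/CaCO3 poisoned with Pb(OAc)2, quinoline, EtOAc, rt
Reagents that add atoms: none
Why: Semihydrogenation over the lead-poisoned palladium catalyst (Lindlar-type reduction) stops at the monosubstituted alkene and does not touch the aryl bromide.

Step 4
Reactants: 5 1-bromo-2-(2-methylbut-3-en-2-yloxy)-4-(triisopropylsilyloxy)benzene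
Product: 6 6-bromo-2-prenyl-3-(triisopropylsilyloxy)phenol
Conditions: PhMe, 120 °C (sealed tube, base-washed glass)
Reagents that add atoms: none
Why: Aromatic Claisen rearrangement ([3,3]-sigmatropic shift): one ortho carbon carries bromine and cannot rearomatise, so the allyl unit should be delivered to the carbon between the two oxygens, with allylic inversion converting the 1,1-dimethylallyl ether into the linear prenyl group.

Step 5
Reactants: 6 6-bromo-2-prenyl-3-(triisopropylsilyloxy)phenol
Product: 7 1-bromo-2-methoxy-3-prenyl-4-(triisopropylsilyloxy)benzene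
Conditions: MeI, K2CO3, acetone, 40 °C
Reagents that add atoms: iodomethane, CI
Why: Williamson O-methylation of the phenoxide under mild carbonate conditions, to which the hindered aryl silyl ether and the alkene are inert.

Step 6
Reactants: 7 1-bromo-2-methoxy-3-prenyl-4-(triisopropylsilyloxy)benzene
Product: 8 2-Ar-4,4,5,5-tetramethyl-1,3,2-dioxaborolane
Conditions: B2pin2, Pd(dppf)Cl2 (3 mol %), KOAc, 1,4-dioxane, 85 °C
Reagents that add atoms: bis(pinacolato)diboron, CC1(C)OB(OC1(C)C)B1OC(C)(C)C(C)(C)O1
Why: Miyaura borylation of the aryl bromide (oxidative addition to zerovalent palladium, acetate-assisted transmetalation with the diboron) is compatible with silyl ethers and isolated alkenes.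

**Pyranone and diazoketone**

Step 7
Reactants: 9 comenic acid (5-hydroxy-4-oxo-4H-pyran-2-carboxylic acid)
Product: 10 methyl 5-hydroxy-4-oxo-4H-pyran-2-carboxylate
Conditions: MeOH, H2SO4 (cat.), reflux
Reagents that add atoms: methanol, CO
Why: Fischer esterification; the enolic 5-hydroxyl is not alkylated under acid catalysis.

Step 8
Reactants: 10 methyl 5-hydroxy-4-oxo-4H-pyran-2-carboxylate
Product: 11 methyl 4-oxo-5-(trifluoromethanesulfonyloxy)-4H-pyran-2-carboxylate
Conditions: Tf2O, pyridine, CH2Cl2, −20 → 0 °C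
Reagents that add atoms: trifluoromethanesulfonic anhydride, O=S(=O)(OS(=O)(=O)C(F)(F)F)C(F)(F)F
Why: O-Sulfonylation of the enolic 5-hydroxyl gives a vinylogous-ester triflate that is activated for oxidative addition.

Step 9
Reactants: 8 2-Ar-4,4,5,5-tetramethyl-1,3,2-dioxaborolane; 11 methyl 4-oxo-5-(trifluoromethanesulfonyloxy)-4H-pyran-2-carboxylate
Product: 12 methyl 5-Ar-4-oxo-4H-pyran-2-carboxylate
Conditions: Pd(OAc)2 (3 mol %), SPhos (6 mol %), K3PO4, THF/H2O (10:1), 50 °C
Reagents that add atoms: none
Why: Suzuki–Miyaura coupling: the electron-poor pyranone triflate adds readily to zerovalent palladium and the biaryl phosphine promotes transmetalation of the ortho-methoxy boronate at a temperature that spares the ester and the silyl ether.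

Step 10
Reactants: 12 methyl 5-Ar-4-oxo-4H-pyran-2-carboxylate
Product: 13 5-Ar-4-oxo-4H-pyran-2-carboxylic acid
Conditions: LiOH·H2O (1.1 equiv), THF/H2O, 0 °C; then cold 0.5 M HCl to pH 3
Reagents that add atoms: lithium hydroxide, [Li+].[OH-]
Why: Saponification of the strongly activated pyranone-2-carboxylate is fast at 0 °C with about one equivalent of hydroxide, conditions under which a hindered triisopropylsilyl aryl ether and the pyranone ring should persist.

Step 11
Reactants: 13 5-Ar-4-oxo-4H-pyran-2-carboxylic acid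
Product: 15 2-(diazoacetyl)-5-Ar-4H-pyran-4-one, via acid chloride 14 (not isolated)
Conditions: Me2C=C(Cl)NMe2 (1.1 equiv), CH2Cl2, 0 °C; then added to CH2N2 (3 equiv), Et2O, −10 → 0 °C
Reagents that add atoms: diazomethane, C=[N+]=[N-]
Why: Acylation of diazomethane by an acid chloride (first stage of the Arndt–Eistert sequence); the chloroenamine makes the chloride without liberating HCl, which protects the prenyl group, and excess diazomethane removes the HCl formed in the acylation.

**Siloxyalkyne**

Step 12
Reactants: 16 ethynylmagnesium bromide (HC≡CMgBr); 17 1-bromo-3-methylbut-2-ene (prenyl bromide)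
Product: 18 5-methylhex-4-en-1-yne
Conditions: CuCl (5 mol %), THF, 0 → 40 °C
Reagents that add atoms: none
Why: Copper-catalysed SN2 allylation of an alkynyl Grignard reagent; attack at the primary carbon of prenyl bromide is favoured over the hindered tertiary terminus and gives the skipped enyne.

Step 13
Reactants: 18 5-methylhex-4-en-1-yne
Product: 21 triisopropyl(5-methylhex-4-en-1-ynyloxy)silane, via lithium acetylide 19 (not isolated), via lithium ynolate 20 (not isolated)
Conditions: n-BuLi, THF, −78 °C; t-BuOOLi (from t-BuOOH and LiN(SiMe3)2), −78 → 0 °C; TIPSOTf, −78 → 0 °C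
Reagents that add atoms: tert-butyl hydroperoxide, CC(C)(C)OO; triisopropylsilyl trifluoromethanesulfonate, CC(C)[Si](OS(=O)(=O)C(F)(F)F)(C(C)C)C(C)C
Why: Electrophilic oxygenation of a lithium acetylide by lithium tert-butyl peroxide gives the lithium ynolate, which the bulky silyl triflate captures on oxygen, a known route to triisopropylsiloxyalkynes.

**Ring A and deprotection**

Step 14
Reactants: 15 2-(diazoacetyl)-5-Ar-4H-pyran-4-one; 21 triisopropyl(5-methylhex-4-en-1-ynyloxy)silane
Product: 26 5-hydroxy-2'-methoxy-6,3'-diprenyl-7,4'-bis(triisopropylsilyloxy)isoflavone, via pyranonylketene 22 (not isolated), via cyclobutenone 23 (not isolated), via dienylketene 24 (not isolated), via cyclohexadienone 25 (not isolated)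
Conditions: 21 (1.5 equiv), ClCH2CH2Cl (degassed, 0.02 M), hν (365 nm, Pyrex), rt; then 80 °C
Reagents that add atoms: none
Why: Light expels N2 from 15 and the pyranon-2-yl group shifts to the carbene carbon (Wolff rearrangement, forming C8–C8a) to give ketene 22, across whose C=C bond the electron-rich siloxyalkyne adds in a [2+2] cycloaddition (C5–C6 and C7–C8) to give cyclobutenone 23. Warming opens 23 by reversible four-electron electrocyclic ring opening to dienylketene 24, whose six-electron electrocyclization onto the pyranone C8a=C4a bond (C4a–C5) gives dienone 25, and enolisation to the chelated C5 phenol makes the sequence irreversible. The closest known reaction is the second-generation Danheiser benzannulation of aryl, heteroaryl and alkenyl α-diazoketones with triisopropylsiloxyalkynes, in which an arene or alkene π bond plays the part taken here by the vinylogous-ester double bond of ring C. Ring A is closed by this thermally allowed disrotatory 6π electrocyclization of a hexatriene, with no ionic intermediate, and no stereocentre remains because the sp3 centres of 23 and 25 are erased by ring opening and tautomerisation. Regiocontrol is needed at two points: the nucleophilic, prenyl-bearing alkyne carbon must bond to the electrophilic ketene carbonyl carbon, which the polarity of the ynol ether ensures and which places prenyl at C6 between the two oxygens, and the triene can close only onto C4a because the other neighbour of C8a is the ring oxygen. Chemoselectivity rests on exciting the diazoketone at 365 nm, beyond the main pyranone absorption, and on the absence of any acid, base or free hydroxyl that could capture the ketenes or cyclise a prenyl group.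

Step 15
Reactants: 26 5-hydroxy-2'-methoxy-6,3'-diprenyl-7,4'-bis(triisopropylsilyloxy)isoflavone
Product: 27 2'-methoxylupalbigenin
Conditions: Bu4NF (2.5 equiv), AcOH (2.5 equiv), THF, 0 °C
Reagents that add atoms: none
Why: Fluoride-induced cleavage of both aryl silyl ethers (desilylation), buffered with acetic acid so that the polyphenol is not exposed to strong base and no acid strong enough to cyclise a prenyl group onto a neighbouring hydroxyl is present.

**Compound list**

1 | 4-bromoresorcinol | Oc1ccc(Br)c(O)c1 | starting material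
2 | 2-bromo-5-(triisopropylsilyloxy)phenol | Oc1cc(O[Si](C(C)C)(C(C)C)C(C)C)ccc1Br | intermediate
3 | 3-chloro-3-methylbut-1-yne | C#CC(C)(C)Cl | starting material
4 | 1-bromo-2-(2-methylbut-3-yn-2-yloxy)-4-(triisopropylsilyloxy)benzene | C#CC(C)(C)Oc1cc(O[Si](C(C)C)(C(C)C)C(C)C)ccc1Br | intermediate
5 | 1-bromo-2-(2-methylbut-3-en-2-yloxy)-4-(triisopropylsilyloxy)benzene | C=CC(C)(C)Oc1cc(O[Si](C(C)C)(C(C)C)C(C)C)ccc1Br | intermediate
6 | 6-bromo-2-(3-methylbut-2-enyl)-3-(triisopropylsilyloxy)phenol | Oc1c(Br)ccc(O[Si](C(C)C)(C(C)C)C(C)C)c1CC=C(C)C | intermediate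
7 | 1-bromo-2-methoxy-3-(3-methylbut-2-enyl)-4-(triisopropylsilyloxy)benzene | COc1c(Br)ccc(O[Si](C(C)C)(C(C)C)C(C)C)c1CC=C(C)C | intermediate
8 | 2-[2-methoxy-3-(3-methylbut-2-enyl)-4-(triisopropylsilyloxy)phenyl]-4,4,5,5-tetramethyl-1,3,2-dioxaborolane | COc1c(B2OC(C)(C)C(C)(C)O2)ccc(O[Si](C(C)C)(C(C)C)C(C)C)c1CC=C(C)C | intermediate
9 | comenic acid (5-hydroxy-4-oxo-4H-pyran-2-carboxylic acid) | O=C(O)c1cc(=O)c(O)co1 | starting material
10 | methyl 5-hydroxy-4-oxo-4H-pyran-2-carboxylate | COC(=O)c1cc(=O)c(O)co1 | intermediate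
11 | methyl 4-oxo-5-(trifluoromethanesulfonyloxy)-4H-pyran-2-carboxylate | COC(=O)c1cc(=O)c(OS(=O)(=O)C(F)(F)F)co1 | intermediate
12 | methyl 5-[2-methoxy-3-(3-methylbut-2-enyl)-4-(triisopropylsilyloxy)phenyl]-4-oxo-4H-pyran-2-carboxylate | COC(=O)c1cc(=O)c(-c2ccc(O[Si](C(C)C)(C(C)C)C(C)C)c(CC=C(C)C)c2OC)co1 | intermediate
13 | 5-[2-methoxy-3-(3-methylbut-2-enyl)-4-(triisopropylsilyloxy)phenyl]-4-oxo-4H-pyran-2-carboxylic acid | O=C(O)c1cc(=O)c(-c2ccc(O[Si](C(C)C)(C(C)C)C(C)C)c(CC=C(C)C)c2OC)co1 | intermediate
14 | 5-[2-methoxy-3-(3-methylbut-2-enyl)-4-(triisopropylsilyloxy)phenyl]-4-oxo-4H-pyran-2-carbonyl chloride | O=C(Cl)c1cc(=O)c(-c2ccc(O[Si](C(C)C)(C(C)C)C(C)C)c(CC=C(C)C)c2OC)co1 | intermediate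
15 | 2-(diazoacetyl)-5-[2-methoxy-3-(3-methylbut-2-enyl)-4-(triisopropylsilyloxy)phenyl]-4H-pyran-4-one | [N-]=[N+]=CC(=O)c1cc(=O)c(-c2ccc(O[Si](C(C)C)(C(C)C)C(C)C)c(CC=C(C)C)c2OC)co1 | intermediate
16 | ethynylmagnesium bromide | C#C[Mg]Br | starting material
17 | 1-bromo-3-methylbut-2-ene | CC(C)=CCBr | starting material
18 | 5-methylhex-4-en-1-yne | CC(C)=CCC#C | intermediate
19 | (5-methylhex-4-en-1-ynyl)lithium | CC(C)=CCC#C[Li] | intermediate
20 | lithium 5-methylhex-4-en-1-yn-1-olate | CC(C)=CCC#CO[Li] | intermediate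
21 | triisopropyl(5-methylhex-4-en-1-ynyloxy)silane | CC(C)=CCC#CO[Si](C(C)C)(C(C)C)C(C)C | intermediate
22 | 5-[2-methoxy-3-(3-methylbut-2-enyl)-4-(triisopropylsilyloxy)phenyl]-2-(2-oxoethenyl)-4H-pyran-4-one | O=C=Cc1cc(=O)c(-c2ccc(O[Si](C(C)C)(C(C)C)C(C)C)c(CC=C(C)C)c2OC)co1 | intermediate
23 | 4-{5-[2-methoxy-3-(3-methylbut-2-enyl)-4-(triisopropylsilyloxy)phenyl]-4-oxo-4H-pyran-2-yl}-2-(3-methylbut-2-enyl)-3-(triisopropylsilyloxy)cyclobut-2-en-1-one (racemic) | O=C1C(CC=C(C)C)=C(O[Si](C(C)C)(C(C)C)C(C)C)C1c1cc(=O)c(-c2ccc(O[Si](C(C)C)(C(C)C)C(C)C)c(CC=C(C)C)c2OC)co1 | intermediate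
24 | 5-[2-methoxy-3-(3-methylbut-2-enyl)-4-(triisopropylsilyloxy)phenyl]-2-[(1E)-3-(3-methylbut-2-enyl)-4-oxo-2-(triisopropylsilyloxy)buta-1,3-dienyl]-4H-pyran-4-one (ketene carbon and pyranonyl group cis) | O=C=C(CC=C(C)C)/C(O[Si](C(C)C)(C(C)C)C(C)C)=C\c1cc(=O)c(-c2ccc(O[Si](C(C)C)(C(C)C)C(C)C)c(CC=C(C)C)c2OC)co1 | intermediate
25 | 3-[2-methoxy-3-(3-methylbut-2-enyl)-4-(triisopropylsilyloxy)phenyl]-6-(3-methylbut-2-enyl)-7-(triisopropylsilyloxy)-4aH-chromene-4,5-dione (racemic keto tautomer) | O=C1C(CC=C(C)C)=C(O[Si](C(C)C)(C(C)C)C(C)C)C=C2OC=C(-c3ccc(O[Si](C(C)C)(C(C)C)C(C)C)c(CC=C(C)C)c3OC)C(=O)C12 | intermediate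
26 | 5-hydroxy-2'-methoxy-6,3'-bis(3-methylbut-2-enyl)-7,4'-bis(triisopropylsilyloxy)isoflavone | COc1c(-c2coc3cc(O[Si](C(C)C)(C(C)C)C(C)C)c(CC=C(C)C)c(O)c3c2=O)ccc(O[Si](C(C)C)(C(C)C)C(C)C)c1CC=C(C)C | intermediate
27 | 2'-methoxylupalbigenin | COc1c(-c2coc3cc(O)c(CC=C(C)C)c(O)c3c2=O)ccc(O)c1CC=C(C)C | target

**Totals**

Total step count: 15. Longest linear sequence: 11 steps (steps 1–6, 9, 10, 11, 14, 15).

**Steps most likely to fail**

Step 14. The pyranone, or the isoflavone as it accumulates, may absorb the light and divert the excited state into ring rearrangement or decomposition before N2 is lost. Ketene 22 may also dimerise or be captured before the [2+2] step. The fallback generates the same ketene in the dark and sets out from 15. Wolff rearrangement with PhCO2Ag and Et3N in THF/H2O at rt should give [5-Ar-4-oxo-4H-pyran-2-yl]acetic acid F1 (Arndt–Eistert homologation). This acid is used cold and at once, because it is a vinylogous β-keto acid. Me2C=C(Cl)NMe2 in CH2Cl2 at 0 °C should convert it into [5-Ar-4-oxo-4H-pyran-2-yl]acetyl chloride F2. Slow addition of Et3N to F2 and siloxyalkyne 21 in toluene at rt should dehydrochlorinate F2, and the fallback comes back to the route at ketene 22. Cycloaddition to 23 and heating at 80 °C then lead on to 26.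

Step 11. Diazomethane may add as a dipole across the electron-poor C2=C3 bond of the acylpyranone, or HCl may convert the diazoketone into the chloromethyl ketone. The fallback replaces acylation of diazomethane by diazo transfer and sets out from 13 by way of acid chloride 14. Negishi acylation with MeZnCl and Pd(PPh3)4 in THF at 0 °C should give 2-acetyl-5-Ar-4H-pyran-4-one F3. Claisen condensation with LiN(SiMe3)2 and CF3CO2CH2CF3 in THF at −78 °C should give 4,4,4-trifluoro-1-[5-Ar-4-oxo-4H-pyran-2-yl]butane-1,3-dione F4, which is used crude. Detrifluoroacetylative diazo transfer with MsN3, Et3N and H2O in MeCN at rt brings the fallback back to the route at 15.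

Step 9. Under aqueous base, hydrolysis of the pyranone triflate or ester and protodeboronation of the electron-rich ortho-alkoxy boronate may outrun transmetalation. The fallback is a base-free Negishi coupling that sets out from bromide 7 and bypasses step 6. Bromine–lithium exchange with n-BuLi in THF at −78 °C should give [2-methoxy-3-prenyl-4-(triisopropylsilyloxy)phenyl]lithium F5. ZnCl2 should convert it into [2-methoxy-3-prenyl-4-(triisopropylsilyloxy)phenyl]zinc chloride F6. Coupling of F6 with triflate 11 under Pd(OAc)2/SPhos in THF at rt brings the fallback back to the route at 12.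

**Further compounds**

F1 | step 14 | {5-[2-methoxy-3-(3-methylbut-2-enyl)-4-(triisopropylsilyloxy)phenyl]-4-oxo-4H-pyran-2-yl}acetic acid | OC(=O)Cc1cc(=O)c(-c2ccc(O[Si](C(C)C)(C(C)C)C(C)C)c(CC=C(C)C)c2OC)co1
F2 | step 14 | {5-[2-methoxy-3-(3-methylbut-2-enyl)-4-(triisopropylsilyloxy)phenyl]-4-oxo-4H-pyran-2-yl}acetyl chloride | ClC(=O)Cc1cc(=O)c(-c2ccc(O[Si](C(C)C)(C(C)C)C(C)C)c(CC=C(C)C)c2OC)co1
F3 | step 11 | 2-acetyl-5-[2-methoxy-3-(3-methylbut-2-enyl)-4-(triisopropylsilyloxy)phenyl]-4H-pyran-4-one | CC(=O)c1cc(=O)c(-c2ccc(O[Si](C(C)C)(C(C)C)C(C)C)c(CC=C(C)C)c2OC)co1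
F4 | step 11 | 4,4,4-trifluoro-1-{5-[2-methoxy-3-(3-methylbut-2-enyl)-4-(triisopropylsilyloxy)phenyl]-4-oxo-4H-pyran-2-yl}butane-1,3-dione | O=C(CC(=O)C(F)(F)F)c1cc(=O)c(-c2ccc(O[Si](C(C)C)(C(C)C)C(C)C)c(CC=C(C)C)c2OC)co1
F5 | step 9 | [2-methoxy-3-(3-methylbut-2-enyl)-4-(triisopropylsilyloxy)phenyl]lithium | COc1c([Li])ccc(O[Si](C(C)C)(C(C)C)C(C)C)c1CC=C(C)C
F6 | step 9 | [2-methoxy-3-(3-methylbut-2-enyl)-4-(triisopropylsilyloxy)phenyl]zinc chloride | COc1c([Zn]Cl)ccc(O[Si](C(C)C)(C(C)C)C(C)C)c1CC=C(C)C
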